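## Retrosynthetic overview

1. Target 26 ⇐ sixteen-fold O-demethylation of hexadecamethyl ether 25; 25 ⇐ furan ring (B–C bond) closed last by palladium double C–H coupling of diaryl ether 24.
2. 24 ⇐ two Ullmann C–O unions on a dibenzo-1,4-dioxin core (rings C/D): with the A–B bromide 12 at the ring C oxygen and with the E–F–G–H bromide 9 at the ring D oxygen.
3. Core ⇐ one-pot dioxin annulation of 5-hydroxyvanillin 13 with 6-bromoveratraldehyde 14 (Ullmann C–O bond, then a new copper/air C–H cycloetherification); its two formyl groups become ring oxygens by two separate Dakin oxidations.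
4. 9 ⇐ Ullmann ether of phenol 5 (rings G–H) with the symmetric dibromobiaryl 8 (rings E–F, Ullmann homocoupling of two molecules of 7); 5 and 12 both ⇐ 2-bromo-4,6-dimethoxybenzaldehyde 2 by Ullmann/Dakin.
5. Ring order: E–F biaryl → 1,4-dioxin (C/D) → diaryl ethers → furan (B/C).

Assumption: the SMILES has no stereodescriptor and the molecule has no stereocentre; the configuration of the hindered E–F biaryl axis is unspecified, so it is not controlled (8 and all later biaryls are racemic about this axis).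

Ring letters follow the target SMILES from left to right: A (3,5-dioxyphenoxy), B and C (dibenzofuran), D (second dioxin ring), E–F (biaryl), G, H (terminal trioxyphenoxy). Dibenzodioxin locants: ring C = C-1 to C-4, ring D = C-6 to C-9.

## Route

Step 1
Reactants: 1 2,4,6-trimethoxyphenol; 2 2-bromo-4,6-dimethoxybenzaldehyde
Product: 3 2,4-dimethoxy-6-(2,4,6-trimethoxyphenoxy)benzaldehyde
Conditions: CuI (10 mol%), N,N-dimethylglycine·HCl (30 mol%), Cs2CO3, 1,4-dioxane, 100 °C, Ar
Reagents that add atoms: none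
Why: Ullmann diaryl ether synthesis, in which the ortho-formyl group activates the C–Br bond of 2 so that even the 2,6-disubstituted phenoxide of 1 couples; no stereocentre is formed.

Step 2
Reactants: 3 2,4-dimethoxy-6-(2,4,6-trimethoxyphenoxy)benzaldehyde
Product: 5 2,4-dimethoxy-6-(2,4,6-trimethoxyphenoxy)phenol, via aryl formate 4 (not isolated)
Conditions: 30% H2O2, H2SO4 (cat.), MeOH, rt
Reagents that add atoms: hydrogen peroxide, OO
Why: Acid-catalysed Dakin (Baeyer–Villiger-type) oxidation, in which the 2,4,6-trioxygenated aryl group migrates readily and formate 4 is methanolysed in the same pot.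

Step 3
Reactants: 6 1-bromo-3,5-dimethoxybenzene
Product: 7 1-bromo-2-iodo-3,5-dimethoxybenzene
Conditions: NIS (1.05 equiv), MeCN, rt, dark
Reagents that add atoms: N-iodosuccinimide, O=C1CCC(=O)N1I
Why: Electrophilic aromatic iodination at C-2 (para to one OMe, ortho to the other) rather than at the more hindered C-4 between the two methoxy groups.

Step 4
Reactants: 7 1-bromo-2-iodo-3,5-dimethoxybenzene
Product: 8 2,2'-dibromo-4,4',6,6'-tetramethoxy-1,1'-biphenyl
Conditions: activated copper powder (4 equiv), DMF, 140 °C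
Reagents that add atoms: 1-bromo-2-iodo-3,5-dimethoxybenzene (the second molecule of 7 that is joined to the first), COc1cc(Br)c(I)c(OC)c1
Why: Classical Ullmann biaryl homocoupling, in which two molecules of 7 are joined at their iodine-bearing carbons (two CuI lost per biaryl); it is selective for C–I over C–Br and well suited to tetra-ortho-substituted biaryls, and the biaryl axis forms without control (racemic).

Step 5
Reactants: 5 2,4-dimethoxy-6-(2,4,6-trimethoxyphenoxy)phenol; 8 2,2'-dibromo-4,4',6,6'-tetramethoxy-1,1'-biphenyl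
Product: 9 2-bromo-2'-[2,4-dimethoxy-6-(2,4,6-trimethoxyphenoxy)phenoxy]-4,4',6,6'-tetramethoxy-1,1'-biphenyl
Conditions: CuI (20 mol%), picolinic acid (40 mol%), K3PO4, DMSO, 110 °C, Ar; 8 used at 3 equiv and the excess recovered
Reagents that add atoms: none
Why: Ullmann diaryl ether synthesis with the CuI/picolinic acid system for hindered partners; the excess of symmetric dibromide makes the mono-ether the main product.

Step 6
Reactants: 2 2-bromo-4,6-dimethoxybenzaldehyde
Product: 11 2-bromo-4,6-dimethoxyphenol, via aryl formate 10 (not isolated)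
Conditions: 30% H2O2, H2SO4 (cat.), MeOH, rt
Reagents that add atoms: hydrogen peroxide, OO
Why: Acid-catalysed Dakin oxidation of an ortho/para-dimethoxybenzaldehyde with in situ methanolysis of formate 10.

Step 7
Reactants: 11 2-bromo-4,6-dimethoxyphenol; 6 1-bromo-3,5-dimethoxybenzene
Product: 12 1-bromo-2-(3,5-dimethoxyphenoxy)-3,5-dimethoxybenzene
Conditions: CuI (10 mol%), N,N-dimethylglycine·HCl (30 mol%), Cs2CO3, 1,4-dioxane, 105 °C, Ar; 6 used at 3 equiv
Reagents that add atoms: none
Why: Ullmann diaryl ether synthesis in which the phenoxide of 11 couples with the unhindered bromide 6 (in excess), while its own ortho bromide, electron-rich and flanked by oxygen substituents, stays intact.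

Step 8
Reactants: 13 3,4-dihydroxy-5-methoxybenzaldehyde (5-hydroxyvanillin); 14 2-bromo-4,5-dimethoxybenzaldehyde (6-bromoveratraldehyde)
Product: 16 4,6,7-trimethoxydibenzo[b,e][1,4]dioxine-2,9-dicarbaldehyde, via diaryl ether 15 (not isolated)
Conditions: CuI (20 mol%), 1,10-phenanthroline (20 mol%), Cs2CO3 (2.2 equiv), DMSO, 110 °C, N2; then PivOH (1 equiv), air (1 atm), 130 °C
Reagents that add atoms: none
Why: Proposed new method: a one-pot copper-catalysed O-arylation/aerobic C–H cycloetherification that annulates a catechol onto a mono-bromoarene. In the first stage the catecholate's more electron-rich, less hindered 3-oxide (meta to CHO) displaces the ortho-formyl-activated bromide of 14 (any aryl migration by Smiles rearrangement converges on the same ether 15, because the para-formyl phenoxide is the better leaving group). In the second stage the remaining para-formyl phenoxide binds copper, air raises it to a high-valent copper aryloxide, this metalates the only ortho C–H of the veratryl ring, and C–O reductive elimination closes the six-membered dioxin with the regiochemistry fixed by 15. The closest known reaction is the copper-catalysed aerobic cycloetherification of 2-arylphenols carrying a para electron-withdrawing group to dibenzofurans; it has not been shown for 2-aryloxyphenols giving dibenzo-1,4-dioxins or in tandem with an Ullmann coupling.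

Step 9
Reactants: 16 4,6,7-trimethoxydibenzo[b,e][1,4]dioxine-2,9-dicarbaldehyde
Product: 17 6-hydroxy-4,7-dimethoxydibenzo[b,e][1,4]dioxine-2,9-dicarbaldehyde
Conditions: LiCl (5 equiv), DMF, 140 °C; aq. HCl work-up
Reagents that add atoms: none
Why: Nucleophilic O-demethylation (SN2 attack of chloride on methyl), selective because the 6-OMe is the only methyl ether para (or ortho) to a formyl group and so the only one with a good phenoxide leaving group.

Step 10
Reactants: 17 6-hydroxy-4,7-dimethoxydibenzo[b,e][1,4]dioxine-2,9-dicarbaldehyde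
Product: 20 6-hydroxy-4,7,9-trimethoxydibenzo[b,e][1,4]dioxine-2-carbaldehyde, via aryl formate 18 (not isolated), via hydroquinone 19 (not isolated)
Conditions: H2O2 (1.2 equiv), aq. NaOH, THF, 0 °C, Ar; Na2S2O4, aq. HCl work-up under Ar; then MeI (1.05 equiv), K2CO3 (1.1 equiv), acetone, rt
Reagents that add atoms: hydrogen peroxide, OO; iodomethane, CI
Why: Classical Dakin oxidation, which needs a free para hydroxyl and so touches only the 9-formyl group, then Williamson methylation of the less hindered 9-OH (one ortho oxygen) in preference to the 6-OH (two ortho oxygens).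

Step 11
Reactants: 20 6-hydroxy-4,7,9-trimethoxydibenzo[b,e][1,4]dioxine-2-carbaldehyde; 9 2-bromo-2'-[2,4-dimethoxy-6-(2,4,6-trimethoxyphenoxy)phenoxy]-4,4',6,6'-tetramethoxy-1,1'-biphenyl
Product: 21 6-{[2'-(2,4-dimethoxy-6-(2,4,6-trimethoxyphenoxy)phenoxy)-4,4',6,6'-tetramethoxy-1,1'-biphenyl-2-yl]oxy}-4,7,9-trimethoxydibenzo[b,e][1,4]dioxine-2-carbaldehyde
Conditions: CuI (30 mol%), picolinic acid (60 mol%), K3PO4, DMSO, 115 °C, Ar
Reagents that add atoms: none
Why: Ullmann diaryl ether synthesis between the electron-rich 2,6-dioxygenated phenoxide of 20 (the only free OH) and the remaining aryl bromide of 9, using the ligand system made for hindered partners; the non-enolisable aldehyde tolerates the base.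

Step 12
Reactants: 21 the aldehyde from step 11
Product: 23 6-{[2'-(2,4-dimethoxy-6-(2,4,6-trimethoxyphenoxy)phenoxy)-4,4',6,6'-tetramethoxy-1,1'-biphenyl-2-yl]oxy}-4,7,9-trimethoxydibenzo[b,e][1,4]dioxin-2-ol, via aryl formate 22 (not isolated)
Conditions: mCPBA (1.2 equiv), NaHCO3, CH2Cl2, 0 °C; then K2CO3 (cat.), MeOH, rt
Reagents that add atoms: 3-chloroperoxybenzoic acid, OOC(=O)c1cccc(Cl)c1
Why: Baeyer–Villiger (Dakin-type) oxidation with a peracid, in which the para-aryloxy-substituted aryl group migrates, run cold and buffered so the electron-rich rings are not attacked; methanolysis of formate 22 frees the phenol.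

Step 13
Reactants: 23 the phenol from step 12; 12 1-bromo-2-(3,5-dimethoxyphenoxy)-3,5-dimethoxybenzene
Product: 24 the 2-O-[2-(3,5-dimethoxyphenoxy)-3,5-dimethoxyphenyl] ether of 23 (rings A–H all in place, furan still open)
Conditions: CuI (20 mol%), N,N-dimethylglycine·HCl (40 mol%), Cs2CO3, 1,4-dioxane, 110 °C, Ar; 12 used at 1.5 equiv
Reagents that add atoms: none
Why: Ullmann diaryl ether synthesis between the only free, unhindered phenol of 23 and the aryl bromide of 12.

Step 14
Reactants: 24 the diaryl ether from step 13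
Product: 25 hexadecamethyl ether of the target (dibenzofuran closed)
Conditions: Pd(OAc)2 (20 mol%), K2CO3 (20 mol%), PivOH, air, 110 °C
Reagents that add atoms: none
Why: Palladium-catalysed oxidative intramolecular double C–H coupling of a diaryl ether to a dibenzofuran (divalent palladium, air as terminal oxidant): only the B–C ether in 24 has a free ortho C–H on both rings, ring B offers only one such position, and on ring C the C–H next to the dioxin oxygen is less hindered than the one next to the 4-OMe and leads to the less crowded bay.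

Step 15
Reactants: 25 hexadecamethyl ether of the target
Product: 26 target CNP0192765.0
Conditions: BBr3 (30 equiv), CH2Cl2, −78 °C to rt; MeOH then H2O quench
Reagents that add atoms: none
Why: Lewis-acid O-demethylation of all sixteen aryl methyl ethers with BBr3, which leaves diaryl ether, dibenzofuran and dibenzodioxin C–O bonds intact; staying at or below room temperature avoids acid-induced furan closure of the E–F biphenol.

## Compound list

1 | 2,4,6-trimethoxyphenol | COc1cc(OC)c(O)c(OC)c1 | starting material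
2 | 2-bromo-4,6-dimethoxybenzaldehyde | O=Cc1c(Br)cc(OC)cc1OC | starting material
3 | 2,4-dimethoxy-6-(2,4,6-trimethoxyphenoxy)benzaldehyde | O=Cc1c(Oc2c(OC)cc(OC)cc2OC)cc(OC)cc1OC | intermediate
4 | 2,4-dimethoxy-6-(2,4,6-trimethoxyphenoxy)phenyl formate | O=COc1c(Oc2c(OC)cc(OC)cc2OC)cc(OC)cc1OC | intermediate
5 | 2,4-dimethoxy-6-(2,4,6-trimethoxyphenoxy)phenol | Oc1c(Oc2c(OC)cc(OC)cc2OC)cc(OC)cc1OC | intermediate
6 | 1-bromo-3,5-dimethoxybenzene | COc1cc(Br)cc(OC)c1 | starting material
7 | 1-bromo-2-iodo-3,5-dimethoxybenzene | COc1cc(Br)c(I)c(OC)c1 | intermediate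
8 | 2,2'-dibromo-4,4',6,6'-tetramethoxy-1,1'-biphenyl | COc1cc(Br)c(-c2c(Br)cc(OC)cc2OC)c(OC)c1 | intermediate
9 | 2-bromo-2'-[2,4-dimethoxy-6-(2,4,6-trimethoxyphenoxy)phenoxy]-4,4',6,6'-tetramethoxy-1,1'-biphenyl | COc1cc(Br)c(-c2c(OC)cc(OC)cc2Oc2c(OC)cc(OC)cc2Oc2c(OC)cc(OC)cc2OC)c(OC)c1 | intermediate
10 | 2-bromo-4,6-dimethoxyphenyl formate | O=COc1c(Br)cc(OC)cc1OC | intermediate
11 | 2-bromo-4,6-dimethoxyphenol | Oc1c(Br)cc(OC)cc1OC | intermediate
12 | 1-bromo-2-(3,5-dimethoxyphenoxy)-3,5-dimethoxybenzene | COc1cc(OC)cc(Oc2c(Br)cc(OC)cc2OC)c1 | intermediate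
13 | 3,4-dihydroxy-5-methoxybenzaldehyde | COc1cc(C=O)cc(O)c1O | starting material
14 | 2-bromo-4,5-dimethoxybenzaldehyde | COc1cc(Br)c(C=O)cc1OC | starting material
15 | 2-(5-formyl-2-hydroxy-3-methoxyphenoxy)-4,5-dimethoxybenzaldehyde | COc1cc(C=O)cc(Oc2cc(OC)c(OC)cc2C=O)c1O | intermediate
16 | 4,6,7-trimethoxydibenzo[b,e][1,4]dioxine-2,9-dicarbaldehyde | COc1cc(C=O)cc2Oc3c(C=O)cc(OC)c(OC)c3Oc12 | intermediate
17 | 6-hydroxy-4,7-dimethoxydibenzo[b,e][1,4]dioxine-2,9-dicarbaldehyde | COc1cc(C=O)cc2Oc3c(C=O)cc(OC)c(O)c3Oc12 | intermediate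
18 | 8-formyl-4-hydroxy-3,6-dimethoxydibenzo[b,e][1,4]dioxin-1-yl formate (9-O-formate of 19) | COc1cc(C=O)cc2Oc3c(OC=O)cc(OC)c(O)c3Oc12 | intermediate
19 | 6,9-dihydroxy-4,7-dimethoxydibenzo[b,e][1,4]dioxine-2-carbaldehyde | COc1cc(C=O)cc2Oc3c(O)cc(OC)c(O)c3Oc12 | intermediate
20 | 6-hydroxy-4,7,9-trimethoxydibenzo[b,e][1,4]dioxine-2-carbaldehyde | COc1cc(C=O)cc2Oc3c(OC)cc(OC)c(O)c3Oc12 | intermediate
21 | 6-{[2'-(2,4-dimethoxy-6-(2,4,6-trimethoxyphenoxy)phenoxy)-4,4',6,6'-tetramethoxy-1,1'-biphenyl-2-yl]oxy}-4,7,9-trimethoxydibenzo[b,e][1,4]dioxine-2-carbaldehyde | COc1cc(C=O)cc2Oc3c(OC)cc(OC)c(Oc4cc(OC)cc(OC)c4-c4c(OC)cc(OC)cc4Oc4c(OC)cc(OC)cc4Oc4c(OC)cc(OC)cc4OC)c3Oc12 | intermediate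
22 | 2-O-formate of phenol 23 | COc1cc(OC=O)cc2Oc3c(OC)cc(OC)c(Oc4cc(OC)cc(OC)c4-c4c(OC)cc(OC)cc4Oc4c(OC)cc(OC)cc4Oc4c(OC)cc(OC)cc4OC)c3Oc12 | intermediate
23 | 2-hydroxy analogue of 21 (CHO replaced by OH) | COc1cc(O)cc2Oc3c(OC)cc(OC)c(Oc4cc(OC)cc(OC)c4-c4c(OC)cc(OC)cc4Oc4c(OC)cc(OC)cc4Oc4c(OC)cc(OC)cc4OC)c3Oc12 | intermediate
24 | 2-O-[2-(3,5-dimethoxyphenoxy)-3,5-dimethoxyphenyl] ether of 23 | COc1cc(Oc5cc(OC)cc(OC)c5Oc5cc(OC)cc(OC)c5)cc2Oc3c(OC)cc(OC)c(Oc4cc(OC)cc(OC)c4-c4c(OC)cc(OC)cc4Oc4c(OC)cc(OC)cc4Oc4c(OC)cc(OC)cc4OC)c3Oc12 | intermediate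
25 | hexadecamethyl ether of the target | COc1cc(OC)cc(Oc2c(OC)cc(OC)c3c2oc2cc(OC)c4c(c23)Oc2c(OC)cc(OC)c(Oc3cc(OC)cc(OC)c3-c3c(OC)cc(OC)cc3Oc3c(OC)cc(OC)cc3Oc3c(OC)cc(OC)cc3OC)c2O4)c1 | intermediate
26 | CNP0192765.0 | Oc1cc(O)cc(Oc2c(O)cc(O)c3c2oc2cc(O)c4c(c23)Oc2c(O)cc(O)c(Oc3cc(O)cc(O)c3-c3c(O)cc(O)cc3Oc3c(O)cc(O)cc3Oc3c(O)cc(O)cc3O)c2O4)c1 | target

## Step count and risks

Total steps: 15. Longest linear sequence: 8 steps (steps 8–15; equally 1, 2, 5, 11–15 or 3, 4, 5, 11–15).

The three steps most likely to fail: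

Step 8 (new one-pot dioxin annulation). The aerobic copper stage may oxidise the formyl groups or fail to metalate the veratryl C–H. The fallback uses known chemistry, sets out from 13 and comes back at 16. It is the classical two-fold Ullmann condensation of a catechol with an ortho-dibromoarene: 13 is heated with commercial 2,3-dibromo-4,5-dimethoxybenzaldehyde F1 (CuI, Cs2CO3, DMSO, 120–140 °C, N2). The bromide ortho to the formyl group reacts first with the meta oxygen of the catecholate to give 3-bromo-2-(5-formyl-2-hydroxy-3-methoxyphenoxy)-4,5-dimethoxybenzaldehyde F2, and the para-formyl phenoxide then closes onto the second bromide intramolecularly to give 16.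

Step 11 (C–O union of two hindered fragments). If the 2,6-dioxygenated phenol 20 does not couple with the ortho-aryl bromide 9, the E–F biaryl bond is made last instead of being carried in 9. This fallback sets out from 20 (and uses 5 and 6) and comes back at 21. Bromination of 6 (NBS, MeCN) gives 1,2-dibromo-3,5-dimethoxybenzene F3. Ullmann coupling of 20 with F3 at its less hindered bromide (CuI, N,N-dimethylglycine, Cs2CO3) gives 6-(2-bromo-3,5-dimethoxyphenoxy)-4,7,9-trimethoxydibenzo[b,e][1,4]dioxine-2-carbaldehyde F4. The same coupling of 5 with F3 gives 2-bromo-1-[2,4-dimethoxy-6-(2,4,6-trimethoxyphenoxy)phenoxy]-3,5-dimethoxybenzene F5. Bromine–lithium exchange on F5 (n-BuLi, THF, −78 °C) and trapping with 2-isopropoxy-4,4,5,5-tetramethyl-1,3,2-dioxaborolane gives its pinacol boronate F6. Suzuki–Miyaura coupling of F4 with F6 (Pd(OAc)2, SPhos, K3PO4, toluene/H2O, 100 °C) forms the tetra-ortho-substituted biaryl and delivers 21.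

Step 14 (late oxidative double C–H cyclisation). If the oxidative conditions degrade 24 or give mixtures at ring C, the furan is closed by a halogen-directed direct arylation under zerovalent palladium, without oxidant and before ring A is attached. The ring C site is then chosen in a concerted metalation–deprotonation step that favours the more acidic C–H flanked by two aryloxy-bearing carbons. This fallback sets out from 23 and comes back at 25. Bromination of 2 (NBS, MeCN) gives 2,3-dibromo-4,6-dimethoxybenzaldehyde F7. Ullmann coupling of 23 with F7 at the bromide ortho to the formyl group gives the bromo aldehyde diaryl ether F8. Intramolecular direct arylation (Pd(OAc)2, PCy3·HBF4, K2CO3, DMA, 130 °C) closes the furan to the dibenzofuran aldehyde F9. Baeyer–Villiger oxidation (mCPBA, NaHCO3, CH2Cl2; then K2CO3, MeOH) gives, through the aryl formate F10, the dibenzofuran phenol F11. Ullmann coupling of F11 with 6 installs ring A and gives 25.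

Further compounds
F1 | step 8 | 2,3-dibromo-4,5-dimethoxybenzaldehyde | COc1cc(C=O)c(Br)c(Br)c1OC
F2 | step 8 | 3-bromo-2-(5-formyl-2-hydroxy-3-methoxyphenoxy)-4,5-dimethoxybenzaldehyde | COc1cc(C=O)cc(Oc2c(Br)c(OC)c(OC)cc2C=O)c1O
F3 | step 11 | 1,2-dibromo-3,5-dimethoxybenzene | COc1cc(Br)c(Br)c(OC)c1
F4 | step 11 | 6-(2-bromo-3,5-dimethoxyphenoxy)-4,7,9-trimethoxydibenzo[b,e][1,4]dioxine-2-carbaldehyde | COc1cc(C=O)cc2Oc3c(OC)cc(OC)c(Oc4cc(OC)cc(OC)c4Br)c3Oc12
F5 | step 11 | 2-bromo-1-[2,4-dimethoxy-6-(2,4,6-trimethoxyphenoxy)phenoxy]-3,5-dimethoxybenzene | COc1cc(OC)c(Br)c(Oc2c(OC)cc(OC)cc2Oc2c(OC)cc(OC)cc2OC)c1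
F6 | step 11 | pinacol boronate of F5 (Br replaced by 4,4,5,5-tetramethyl-1,3,2-dioxaborolan-2-yl) | COc1cc(OC)c(B2OC(C)(C)C(C)(C)O2)c(Oc2c(OC)cc(OC)cc2Oc2c(OC)cc(OC)cc2OC)c1
F7 | step 14 | 2,3-dibromo-4,6-dimethoxybenzaldehyde | O=Cc1c(Br)c(Br)c(OC)cc1OC
F8 | step 14 | 2-O-(3-bromo-2-formyl-4,6-dimethoxyphenyl) ether of 23 | COc1cc(Oc5c(Br)c(OC)cc(OC)c5C=O)cc2Oc3c(OC)cc(OC)c(Oc4cc(OC)cc(OC)c4-c4c(OC)cc(OC)cc4Oc4c(OC)cc(OC)cc4Oc4c(OC)cc(OC)cc4OC)c3Oc12
F9 | step 14 | dibenzofuran aldehyde (25 with the ring A aryloxy group replaced by CHO) | O=Cc1c(OC)cc(OC)c2c1oc1cc(OC)c3c(c12)Oc1c(OC)cc(OC)c(Oc2cc(OC)cc(OC)c2-c2c(OC)cc(OC)cc2Oc2c(OC)cc(OC)cc2Oc2c(OC)cc(OC)cc2OC)c1O3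
F10 | step 14 | aryl formate of F11 | O=COc1c(OC)cc(OC)c2c1oc1cc(OC)c3c(c12)Oc1c(OC)cc(OC)c(Oc2cc(OC)cc(OC)c2-c2c(OC)cc(OC)cc2Oc2c(OC)cc(OC)cc2Oc2c(OC)cc(OC)cc2OC)c1O3
F11 | step 14 | dibenzofuran phenol (25 with the ring A aryloxy group replaced by OH) | Oc1c(OC)cc(OC)c2c1oc1cc(OC)c3c(c12)Oc1c(OC)cc(OC)c(Oc2cc(OC)cc(OC)c2-c2c(OC)cc(OC)cc2Oc2c(OC)cc(OC)cc2Oc2c(OC)cc(OC)cc2OC)c1O3
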